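## The problem

Niruriflavone is a 2-(4-methoxyphenyl)chromen-4-one: ring C is the pyranone, ring B the anisyl group on C2, and ring A carries hydroxyls at C5 and C7 with a sulfonic acid on C6 between them. There is no stereocentre, so the task is one of regiochemistry and functional-group handling. The only stereochemical element in the route is the geometry of an enol ether double bond that disappears into ring C.

Three things have to be settled. First, sulfur must sit on C6 and not on C8; both carbons lie between two oxygens in a 5,7-dioxygenated flavone, so late sulfonation offers no dependable control. Second, the three phenolic oxygens must end differentiated, two free and one methylated. Third, ring C has to be closed onto a ring A that already bears an electron-withdrawing sulfonyl group.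

The sensitive groups are the arenesulfonic acid, the pyranone and the 4'-methyl ether. The sulfonic acid is very polar and, on so electron-rich a ring, liable to ipso-protonation and loss of SO3 in hot acid, so it is masked until the last step. The pyranone is opened at C2 by hydroxide or alkoxide. The 4'-methyl ether must outlive the unmasking of O5 and O7.

The enabling feature is that C6 is para to C8a and lies between C5 and C7. A ring A precursor of the type 4-hydroxy-2,6-dialkoxybenzenesulfonate therefore has a mirror plane through S, C6, C8a and O1. Its two carbons ortho to the hydroxyl are equivalent, and whichever becomes C4a, sulfur ends on C6.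

## Retrosynthesis

**Sulfonic acid from its ester.** The target 18 is traced to its neopentyl ester 16 by cutting the O–CH2 bond of the ester; the sodium salt 17 lies between them. A neutral ester keeps every intermediate soluble and chromatographable and protects the C6–S bond from acid. The forward step needs a non-basic nucleophile that attacks the neopentyl carbon without touching the pyranone or the methyl ether.

**Free phenols from isopropyl ethers.** Compound 16 comes from the bis(isopropyl) ether 15 by cutting the two O–CH(CH3)2 bonds. Isopropyl is chosen over methyl or benzyl for three reasons: it can be removed beside the 4'-methyl ether, it survives butyllithium, and it directs lithiation. The forward reaction asks for a Lewis acid that discriminates secondary from methyl ethers.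

**Ring C by the C4–C4a bond (key cut).** Flavone 15 is opened at C4–C4a to the (Z)-β-aryloxycinnamic acid 13, activated in the forward direction as the mixed anhydride 14.
- The neighbouring cuts (O1–C2 by cyclodehydration of a diketone, or C2–C1' by coupling) all need an ortho-hydroxyaryl ketone of ring A first. That means the same aryl–carbonyl bond made intermolecularly, with one of three oxygens of an acylated phloroglucinol sulfonate still to be singled out.
- The C4–C4a cut makes the bond intramolecularly and uses the one oxygen that is already unique.
- The precursor is simpler by one ring, and the mirror plane of its arene removes the 6- versus 8-sulfonate question.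
- The forward reaction asks only that a carbon meta to the sulfonyl group remains nucleophilic enough.

**Enol ether C–O bond.** Acid 13 comes from ethyl ester 12, and 12 is cut at O1–C2 into phenol 10 and the purchasable ynoate 11. This is the convergent cut: ring A on one side, ring B with C2, C3 and C4 on the other. The forward reaction is an oxa-Michael addition whose anti course places the ester cis to the aryloxy group, followed by a mild ester hydrolysis.

**Phenol oxygen by C–H functionalisation.** Phenol 10 is cut at the aryl C–O bond para to sulfur and traced, through boronate 9, to sulfonate 7 and bis(pinacolato)diboron 8. Starting from phloroglucinol would require statistical differentiation of three oxygens. In 7 only one ring hydrogen lacks an ortho neighbour, and it lies on the mirror plane, so sterically governed borylation is unambiguous. The forward reaction must tolerate a sulfonate ester.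

**C–S bond and the ethers.** Sulfonate 7 is cut at S–O into sulfonyl chloride 5 and neopentyl alcohol 6. Chloride 5 is cut at C–S and traced through sulfinate 4 and aryllithium 3 to 1,3-diisopropoxybenzene 2, and 2 to resorcinol 1. Electrophilic sulfonation of 2 would go para to one oxygen; lithiation between the two oxygens reverses this and places sulfur where C6 needs it.

## Roads not taken

**Alternative 1:** Ring A is dissected at C8–C8a, C7–C8, C5–C6 and C4a–C5, leaving a pyranone that supplies C4a and C8a.
- Forward key step: irradiation of diazo ketone A2 gives a pyranyl vinylketene by Wolff rearrangement. This undergoes (2+2) cycloaddition with the thio-substituted tert-butyl ynol ether A3. Four-electron opening of the cyclobutenone and six-electron closure then give phenol A1.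
- Merits: ring A is built in one operation, and the mechanism fixes O5, S6 and O7 in order, because the ketene carbon bonds to the sulfur-bearing alkyne carbon. No deactivated arene has to be acylated. O5 and O7 emerge already differentiated.
- Weak points: sulfur arrives as a thioether. It must be unmasked by retro-Michael cleavage and oxidised by six electrons to the sulfonic acid on an electron-rich, phenol-bearing ring next to an enone, where disulfide formation and ring oxidation compete. A2 and A3 each need several steps, and A3 is an unusual, probably labile alkyne. The pyranone double bond must act as the vinyl partner of the electrocyclisation, and the aryl pyranone is itself photoactive.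
- Comparison: this road is more convergent and avoids the Friedel–Crafts closure on a sulfonyl-bearing ring, which is the weak point of the chosen plan. The chosen plan offers in return that sulfur is at its final oxidation state from step 2, the starting materials are cheap, and every step is of a known type.

**Alternative 2:** The cut is at C5–C6 and C6–C7; C6 is inserted as the methylene of neopentyl methanesulfonate A6 between two ester carbons of pyranone diester A5.
- Forward key step: lithiated A6 is acylated by the ring ester and then, as the β-keto sulfonate anion, by the side-chain ester, and the product aromatises to A4.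
- Merits: A4 is identical with compound 16 of the chosen route, so this road would arrive one step from the target with both phenols free and no phenol protection at all. The position of sulfur is guaranteed because it rides on the inserted carbon.
- Weak points: the side-chain CH2 of A5 is flanked by an ester and the vinylogous ester carbon of the pyranone. It is more acidic than A6, so proton transfer should quench the nucleophile and deactivate the very ester that must react second. The carbanion can also add to the pyranone at its oxygen-bearing carbons and open the ring. The second acylation asks a stabilised, hindered anion to attack an enolised ester. A5 is itself a multi-step compound.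
- Comparison: if the condensation worked, this road would be shorter and free of ether protecting groups, a real advantage. The chosen plan offers in return that nothing in it depends on ordering three acidities in one flask.

**Alternative 3:** The cut is at the C5–O and C7–O bonds only.
- Forward key step: two equivalents of benzyl alcohol with NaH displace both fluorides of difluoroflavone sulfonate A8 to give A7. Both fluorides are ortho to the sulfonyl group and ortho or para to the carbonyl-bearing carbon.
- Merits: the substitution is of a very reliable type. The benzyl ethers would later fall to hydrogenolysis, which is gentler than BCl3 and orthogonal to the methyl ether and the neopentyl ester.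
- Weak points: the step forms no skeletal bond and closes no ring. The difficulty is moved into A8, whose ring C would have to be closed onto an arene bearing two fluorines and a sulfonyl group, far less nucleophilic than a dialkoxy arene. Benzyloxide can also attack C2 of the chromone and the sulfur of the sulfonate ester. Bringing both oxygens in late costs steps.
- Comparison: as a single step, the substitution is more certain than the ring closure of the chosen plan, and its deprotection is milder. The chosen plan offers in return that the oxygens are present from resorcinol onward and that its key step builds the ring.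

Key step: step 7

Assumption: the target is taken as the free sulfonic acid as drawn, so the sodium salt formed in the last step is acidified before isolation.

## Route

Step 1
Reactants: 1 resorcinol
Product: 2 1,3-diisopropoxybenzene
Conditions: 2-bromopropane, K2CO3, DMF, 70 °C
Reagents that add atoms: 2-bromopropane, CC(C)Br
Why: Williamson ether synthesis; both phenoxide oxygens are alkylated in a dipolar aprotic solvent, where O-alkylation outruns C-alkylation and elimination only consumes excess bromide.

Step 2
Reactants: 2 1,3-diisopropoxybenzene
Product: 5 2,6-diisopropoxybenzenesulfonyl chloride, via 2,6-diisopropoxyphenyllithium 3 (not isolated), via lithium 2,6-diisopropoxybenzenesulfinate 4 (not isolated)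
Conditions: n-BuLi, THF, 0 °C → rt; SO2, −78 °C → rt; N-chlorosuccinimide, CH2Cl2, 0 °C
Reagents that add atoms: sulfur dioxide, O=S=O; N-chlorosuccinimide, O=C1CCC(=O)N1Cl
Why: Directed ortho-metalation takes the hydrogen between the two alkoxy groups, SO2 traps the aryllithium as the sulfinate, and N-chlorosuccinimide chlorinates sulfur (oxidative chlorination of a sulfinate). Sulfur is thereby placed on the future C6, where electrophilic sulfonation of 2 would not go.

Step 3
Reactants: 5 2,6-diisopropoxybenzenesulfonyl chloride; 6 neopentyl alcohol (2,2-dimethylpropan-1-ol)
Product: 7 neopentyl 2,6-diisopropoxybenzenesulfonate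
Conditions: pyridine, 4-(dimethylamino)pyridine (cat.), CH2Cl2, 0 °C → rt
Reagents that add atoms: none
Why: Sulfonylation of a primary alcohol under nucleophilic catalysis. The neopentyl ester is chosen because substitution at its CH2 is so slow that the phenoxide of step 5 and the hydroxide of step 6 should not dealkylate it, and it is stable to trifluoroacetic acid.

Step 4
Reactants: 7 neopentyl 2,6-diisopropoxybenzenesulfonate; 8 bis(pinacolato)diboron
Product: 10 neopentyl 4-hydroxy-2,6-diisopropoxybenzenesulfonate, via neopentyl 2,6-diisopropoxy-4-(pinacolatoboryl)benzenesulfonate 9 (not isolated)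
Conditions: [Ir(OMe)(cod)]2 (cat.), 4,4'-di-tert-butyl-2,2'-bipyridine (cat.), THF, 80 °C; then KHSO5 (as 2KHSO5·KHSO4·K2SO4), acetone/H2O, rt
Reagents that add atoms: potassium peroxymonosulfate (KHSO5), [K+].[O-]S(=O)(=O)OO
Why: Iridium-catalysed aromatic C–H borylation is sterically governed and takes the only ring hydrogen without an ortho substituent, the one para to sulfur on the mirror plane. Oxidation of the C–B bond in the same flask (one-pot borylation–oxidation) gives the phenol oxygen that becomes O1.

Step 5
Reactants: 10 neopentyl 4-hydroxy-2,6-diisopropoxybenzenesulfonate; 11 ethyl 3-(4-methoxyphenyl)prop-2-ynoate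
Product: 12 ethyl (Z)-3-[3,5-diisopropoxy-4-(neopentyloxysulfonyl)phenoxy]-3-(4-methoxyphenyl)acrylate
Conditions: Cs2CO3 (0.3 equiv), DMF, 80 °C
Reagents that add atoms: none
Why: Base-catalysed oxa-Michael addition of a phenoxide to an arylpropiolate. Protonation anti to the incoming oxygen should give the Z enol ether, with the ester cis to the aryloxy group, and the neopentyl ester resists the phenoxide.

Step 6
Reactants: 12 ethyl (Z)-3-[3,5-diisopropoxy-4-(neopentyloxysulfonyl)phenoxy]-3-(4-methoxyphenyl)acrylate
Product: 13 (Z)-3-[3,5-diisopropoxy-4-(neopentyloxysulfonyl)phenoxy]-3-(4-methoxyphenyl)acrylic acid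
Conditions: LiOH·H2O, THF/H2O, rt → 40 °C; then 1 M HCl to pH 3
Reagents that add atoms: lithium hydroxide, [Li+].[OH-]
Why: Saponification of the ethyl ester, as in the classical β-aryloxycinnamic acid route to flavones. The donor anisyl group on the β-carbon and the carboxylate once formed both disfavour conjugate attack, and the hindered neopentyl sulfonate is inert to hydroxide at this temperature.

Step 7
Reactants: 13 (Z)-3-[3,5-diisopropoxy-4-(neopentyloxysulfonyl)phenoxy]-3-(4-methoxyphenyl)acrylic acid
Product: 15 neopentyl 5,7-diisopropoxy-2-(4-methoxyphenyl)-4-oxo-4H-chromene-6-sulfonate, via acyl trifluoroacetate mixed anhydride 14 (not isolated)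
Conditions: (CF3CO)2O, CH2Cl2, 0 °C → 40 °C
Reagents that add atoms: none
Why: (CF3CO)2O converts acid 13 into mixed anhydride 14, an acylium equivalent held cis to the aryloxy group by the Z double bond. The ring carbon ortho to the ether oxygen attacks the acyl carbon, trifluoroacetate leaves, and loss of a proton from the Wheland intermediate gives the pyranone (intramolecular Friedel–Crafts acylation). The closest known reaction types are the acid-mediated cyclisation of β-aryloxycinnamic acids to flavones and the anhydride-mediated cycloacylation of aryloxy acids. Ring C closes in a six-membered mode, 6-exo-trig at the acyl carbon, with the carbonyl oxygen remaining outside the ring. No stereocentre is created. The attacked carbon is ortho to O1, ortho to one isopropoxy group, para to the other and only meta to the sulfonyl group, so it should stay nucleophilic enough. Selectivity between the two ortho carbons is not required, because they are related by the mirror plane through S, C6, C8a and O1, so either closure gives the 6-sulfonate and the 8-sulfonate cannot arise. Closure onto the anisyl ring to an indenone is disfavoured by the Z geometry and by the poor nucleophilicity of a carbon meta to methoxy, and any E component should equilibrate through C-protonation by the acid liberated.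

Step 8
Reactants: 15 neopentyl 5,7-diisopropoxy-2-(4-methoxyphenyl)-4-oxo-4H-chromene-6-sulfonate
Product: 16 neopentyl 5,7-dihydroxy-2-(4-methoxyphenyl)-4-oxo-4H-chromene-6-sulfonate
Conditions: BCl3, CH2Cl2, −78 → 0 °C; then MeOH/H2O
Reagents that add atoms: none
Why: Lewis-acid ether cleavage; BCl3 dealkylates secondary isopropyl aryl ethers far faster than aryl methyl ethers, and the 5-ether is further assisted by chelation to the C4 carbonyl. The 4'-methyl ether should remain, and any neopentyl ester ionised here is not lost, because step 9 converges on the same product.

Step 9
Reactants: 16 neopentyl 5,7-dihydroxy-2-(4-methoxyphenyl)-4-oxo-4H-chromene-6-sulfonate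
Product: 18 niruriflavone [5,7-dihydroxy-2-(4-methoxyphenyl)-4-oxo-4H-chromene-6-sulfonic acid], via sodium 5,7-dihydroxy-2-(4-methoxyphenyl)-4-oxo-4H-chromene-6-sulfonate 17 (not isolated)
Conditions: NaN3, DMF, 70 °C; C18 filtration to remove excess NaN3; then 1 M HCl
Reagents that add atoms: none
Why: SN2 dealkylation of the sulfonate ester by azide at the neopentyl CH2, the standard unmasking of neopentyl arenesulfonates. Azide is too weakly basic to open the pyranone or touch the aryl methyl ether, and acidification of salt 17 gives the free acid; the neopentyl azide formed is kept in solution.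

## Compound list

1 | resorcinol (benzene-1,3-diol) | Oc1cccc(O)c1 | starting material
2 | 1,3-diisopropoxybenzene | CC(C)Oc1cccc(OC(C)C)c1 | intermediate
3 | 2,6-diisopropoxyphenyllithium | [Li]c1c(OC(C)C)cccc1OC(C)C | intermediate (not isolated)
4 | lithium 2,6-diisopropoxybenzenesulfinate | [Li+].[O-]S(=O)c1c(OC(C)C)cccc1OC(C)C | intermediate (not isolated)
5 | 2,6-diisopropoxybenzenesulfonyl chloride | CC(C)Oc1cccc(OC(C)C)c1S(=O)(=O)Cl | intermediate
6 | neopentyl alcohol (2,2-dimethylpropan-1-ol) | CC(C)(C)CO | starting material
7 | neopentyl 2,6-diisopropoxybenzenesulfonate | CC(C)Oc1cccc(OC(C)C)c1S(=O)(=O)OCC(C)(C)C | intermediate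
8 | bis(pinacolato)diboron | CC1(C)OB(OC1(C)C)B1OC(C)(C)C(C)(C)O1 | starting material
9 | neopentyl 2,6-diisopropoxy-4-(pinacolatoboryl)benzenesulfonate | CC(C)Oc1cc(B2OC(C)(C)C(C)(C)O2)cc(OC(C)C)c1S(=O)(=O)OCC(C)(C)C | intermediate (not isolated)
10 | neopentyl 4-hydroxy-2,6-diisopropoxybenzenesulfonate | CC(C)Oc1cc(O)cc(OC(C)C)c1S(=O)(=O)OCC(C)(C)C | intermediate
11 | ethyl 3-(4-methoxyphenyl)prop-2-ynoate | CCOC(=O)C#Cc1ccc(OC)cc1 | starting material
12 | ethyl (Z)-3-[3,5-diisopropoxy-4-(neopentyloxysulfonyl)phenoxy]-3-(4-methoxyphenyl)acrylate | CCOC(=O)/C=C(\Oc1cc(OC(C)C)c(S(=O)(=O)OCC(C)(C)C)c(OC(C)C)c1)c1ccc(OC)cc1 | intermediate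
13 | (Z)-3-[3,5-diisopropoxy-4-(neopentyloxysulfonyl)phenoxy]-3-(4-methoxyphenyl)acrylic acid | OC(=O)/C=C(\Oc1cc(OC(C)C)c(S(=O)(=O)OCC(C)(C)C)c(OC(C)C)c1)c1ccc(OC)cc1 | intermediate
14 | mixed anhydride of acid 13 with trifluoroacetic acid, (Z) | FC(F)(F)C(=O)OC(=O)/C=C(\Oc1cc(OC(C)C)c(S(=O)(=O)OCC(C)(C)C)c(OC(C)C)c1)c1ccc(OC)cc1 | intermediate (not isolated)
15 | neopentyl 5,7-diisopropoxy-2-(4-methoxyphenyl)-4-oxo-4H-chromene-6-sulfonate | COc1ccc(-c2cc(=O)c3c(OC(C)C)c(S(=O)(=O)OCC(C)(C)C)c(OC(C)C)cc3o2)cc1 | intermediate
16 | neopentyl 5,7-dihydroxy-2-(4-methoxyphenyl)-4-oxo-4H-chromene-6-sulfonate | COc1ccc(-c2cc(=O)c3c(O)c(S(=O)(=O)OCC(C)(C)C)c(O)cc3o2)cc1 | intermediate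
17 | sodium 5,7-dihydroxy-2-(4-methoxyphenyl)-4-oxo-4H-chromene-6-sulfonate | COc1ccc(-c2cc(=O)c3c(O)c(S(=O)(=O)[O-])c(O)cc3o2)cc1.[Na+] | intermediate (not isolated)
18 | niruriflavone, 5,7-dihydroxy-2-(4-methoxyphenyl)-4-oxo-4H-chromene-6-sulfonic acid | COc1ccc(-c2cc(=O)c3c(O)c(S(=O)(=O)O)c(O)cc3o2)cc1 | target

## Step count and risks

Total step count: 9. Longest linear sequence: 9 steps, from resorcinol 1 to niruriflavone 18; compounds 6, 8 and 11 enter as purchased materials.

Least certain steps:

**Step 7 (key step).** The most likely failure is slow or incomplete acylation. The sulfonyl group lowers the nucleophilicity of the ring, and the isopropoxy group next to the reacting carbon has to twist aside. Forcing the reaction with stronger acid invites loss of an isopropyl group or cleavage of the enol ether.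

The fallback makes the aryl–carbonyl bond by palladium catalysis and sets out from phenol 10. Iodination with N-iodosuccinimide in MeCN should give neopentyl 4-hydroxy-3-iodo-2,6-diisopropoxybenzenesulfonate F1; the two ortho carbons are again equivalent. Carbonylative coupling with commercial 4-ethynylanisole (PdCl2(PPh3)2, CO at 1 atm, Et2NH) would pass through the ortho-hydroxyaryl ynone, neopentyl 4-hydroxy-2,6-diisopropoxy-3-[3-(4-methoxyphenyl)prop-2-ynoyl]benzenesulfonate F2. Its 6-endo-dig oxa-Michael closure returns to the route at flavone 15.

**Step 5.** The addition may stall, because a sulfonyl-stabilised phenoxide is a weak nucleophile and the donor anisyl group makes the ynoate a poor acceptor. Prolonged heating would then allow reversal and scrambling of the alkene geometry.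

The fallback replaces addition by a substitution at a vinyl halide and sets out from ynoate 11. Anti hydroiodination (NaI, AcOH, 70 °C) should give ethyl (Z)-3-iodo-3-(4-methoxyphenyl)acrylate F3. Ullmann-type vinyl C–O coupling with phenol 10 (CuI, N,N-dimethylglycine, Cs2CO3, dioxane, 90 °C), which proceeds with retention, returns to the route at ester 12.

**Step 6.** Hydroxide may add to the β-carbon and expel the stabilised aryloxide of phenol 10 instead of hydrolysing the ester, which would take the enol ether apart.

The fallback avoids hydroxide and sets out from phenol 10. Commercial 4-ethynylanisole is converted (n-BuLi, THF, −78 °C; di-tert-butyl dicarbonate) into tert-butyl 3-(4-methoxyphenyl)prop-2-ynoate F4. Addition of 10 under the conditions of step 5 gives tert-butyl (Z)-3-[3,5-diisopropoxy-4-(neopentyloxysulfonyl)phenoxy]-3-(4-methoxyphenyl)acrylate F5. Acidolysis (CF3CO2H, CH2Cl2, anisole as cation trap, rt) returns to the route at acid 13.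

**Step 8.** The Lewis acid may ionise the neopentyl sulfonate (1,2-methyl shift) alongside the isopropyl ethers, giving mixtures of ester and free acid that are hard to separate. The crowded 7-ether may also react incompletely.

The fallback reverses the order of unmasking and sets out from flavone 15. Tetrabutylammonium azide in MeCN at 70 °C should give tetrabutylammonium 5,7-diisopropoxy-2-(4-methoxyphenyl)-4-oxo-4H-chromene-6-sulfonate F6, which is soluble in CH2Cl2. BCl3 (−78 → 0 °C) then removes both isopropyl groups with no ester left to protect, and aqueous HCl work-up returns to the route at target 18. The same detour places the nucleophilic dealkylation on a substrate without free phenols, should the substitution of step 9 prove sluggish on 16.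

## Further compounds

F1 | step 7 | neopentyl 4-hydroxy-3-iodo-2,6-diisopropoxybenzenesulfonate | CC(C)Oc1cc(O)c(I)c(OC(C)C)c1S(=O)(=O)OCC(C)(C)C
F2 | step 7 | neopentyl 4-hydroxy-2,6-diisopropoxy-3-[3-(4-methoxyphenyl)prop-2-ynoyl]benzenesulfonate | CC(C)Oc1cc(O)c(C(=O)C#Cc2ccc(OC)cc2)c(OC(C)C)c1S(=O)(=O)OCC(C)(C)C
F3 | step 5 | ethyl (Z)-3-iodo-3-(4-methoxyphenyl)acrylate | CCOC(=O)/C=C(\I)c1ccc(OC)cc1
F4 | step 6 | tert-butyl 3-(4-methoxyphenyl)prop-2-ynoate | COc1ccc(cc1)C#CC(=O)OC(C)(C)C
F5 | step 6 | tert-butyl (Z)-3-[3,5-diisopropoxy-4-(neopentyloxysulfonyl)phenoxy]-3-(4-methoxyphenyl)acrylate | CC(C)(C)OC(=O)/C=C(\Oc1cc(OC(C)C)c(S(=O)(=O)OCC(C)(C)C)c(OC(C)C)c1)c1ccc(OC)cc1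
F6 | step 8 | tetrabutylammonium 5,7-diisopropoxy-2-(4-methoxyphenyl)-4-oxo-4H-chromene-6-sulfonate | COc1ccc(-c2cc(=O)c3c(OC(C)C)c(S(=O)(=O)[O-])c(OC(C)C)cc3o2)cc1.CCCC[N+](CCCC)(CCCC)CCCC
A1 | alternative 1 | methyl 3-{[7-tert-butoxy-5-hydroxy-2-(4-methoxyphenyl)-4-oxo-4H-chromen-6-yl]sulfanyl}propanoate | COC(=O)CCSc1c(O)c2c(=O)cc(-c3ccc(OC)cc3)oc2cc1OC(C)(C)C
A2 | alternative 1 | 2-diazo-1-[6-(4-methoxyphenyl)-4-oxo-4H-pyran-2-yl]ethan-1-one | COc1ccc(cc1)-c1cc(=O)cc(o1)C(=O)C=[N+]=[N-]
A3 | alternative 1 | methyl 3-[(2-tert-butoxyethynyl)sulfanyl]propanoate | COC(=O)CCSC#COC(C)(C)C
A4 | alternative 2 | neopentyl 5,7-dihydroxy-2-(4-methoxyphenyl)-4-oxo-4H-chromene-6-sulfonate | COc1ccc(-c2cc(=O)c3c(O)c(S(=O)(=O)OCC(C)(C)C)c(O)cc3o2)cc1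
A5 | alternative 2 | methyl 2-(2-methoxy-2-oxoethyl)-6-(4-methoxyphenyl)-4-oxo-4H-pyran-3-carboxylate | COC(=O)Cc1oc(-c2ccc(OC)cc2)cc(=O)c1C(=O)OC
A6 | alternative 2 | neopentyl methanesulfonate | CS(=O)(=O)OCC(C)(C)C
A7 | alternative 3 | neopentyl 5,7-bis(benzyloxy)-2-(4-methoxyphenyl)-4-oxo-4H-chromene-6-sulfonate | COc1ccc(-c2cc(=O)c3c(OCc4ccccc4)c(S(=O)(=O)OCC(C)(C)C)c(OCc4ccccc4)cc3o2)cc1
A8 | alternative 3 | neopentyl 5,7-difluoro-2-(4-methoxyphenyl)-4-oxo-4H-chromene-6-sulfonate | COc1ccc(-c2cc(=O)c3c(F)c(S(=O)(=O)OCC(C)(C)C)c(F)cc3o2)cc1
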